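**Retrosynthetic overview**

1. Target 22 comes from triol 19 by acylation of its only secondary hydroxyl with O-allyl-protected 4-hydroxybenzoic acid 20, then deallylation.
2. Triol 19 comes from vinylsilane diol 16 by a silicon-directed singlet-oxygen ene reaction and protodesilylation, which install the C6 hydroxyl and the C7=C8 alkene (azulene numbering); 16 comes from ketone 15 by hydroxyl-directed reduction.
3. Ring B (seven-membered) comes from a rhodium-catalysed [5+2] cycloaddition of vinylcyclopropane 12 with silylalkyne 13, which forms C7–C8 and C5–C6 in one operation. The enabling feature is the strained cyclopropane C1–C5–C6 of the bicyclo[3.1.0]hexane 12, which carries the 1-silyloxyvinyl group on bridgehead C1 and opens at its exocyclic bond C1–C6.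
4. 12 comes from bicyclic keto ester 5 (vinyl triflate, Negishi isopropylation, ester to methyl ketone, epoxidation anti to the cyclopropane, enol silylation, hydride opening); 5 comes from diazo keto ester 4 by asymmetric intramolecular cyclopropanation, and 4 from methyl acetoacetate 1 and methallyl chloride 2.
5. Ring order: ring A (five-membered) and the cyclopropane form together in step 3; ring B forms in step 10 at the expense of the cyclopropane.

Key step: step 10

Assumption: the target is the (3R,3aS,4S,6R,8aR) enantiomer read from the SMILES (azulene numbering is used for all hydroazulenes); in step 3 the ligand antipode is the one that delivers (1R,5R)-5.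

**Step 1**
Reactants: 1 methyl acetoacetate; 2 3-chloro-2-methylprop-1-ene
Product: 3 methyl 6-methyl-3-oxohept-6-enoate
Conditions: NaH, THF, 0 °C; n-BuLi, 0 °C; then 2, 0 °C to rt; aq. NH4Cl
Reagents that add atoms: none
Why: Huckin–Weiler γ-alkylation of the acetoacetate dianion, in which the more basic terminal carbanion attacks the allylic chloride; no stereocenter is formed.

**Step 2**
Reactants: 3 methyl 6-methyl-3-oxohept-6-enoate
Product: 4 methyl 2-diazo-6-methyl-3-oxohept-6-enoate
Conditions: 4-acetamidobenzenesulfonyl azide, Et3N, MeCN, 0 °C to rt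
Reagents that add atoms: 4-acetamidobenzenesulfonyl azide, CC(=O)Nc1ccc(cc1)S(=O)(=O)N=[N+]=[N-]
Why: Regitz diazo transfer to the activated methylene of a β-keto ester; no stereocenter is formed.

**Step 3**
Reactants: 4 methyl 2-diazo-6-methyl-3-oxohept-6-enoate
Product: 5 methyl (1R,5R)-5-methyl-2-oxobicyclo[3.1.0]hexane-1-carboxylate
Conditions: [Cu(MeCN)4]PF6 (5 mol %), 2,2'-(propane-2,2-diyl)bis[(4S)-4-tert-butyl-4,5-dihydro-1,3-oxazole] (6 mol %), toluene, 50 °C, slow addition of 4
Reagents that add atoms: none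
Why: Catalytic asymmetric intramolecular cyclopropanation of the copper carbene onto the tethered 1,1-disubstituted alkene should close ring A and the cyclopropane together; the cis fusion is enforced by geometry and the chiral bis(oxazoline) ligand selects the alkene face, setting both quaternary centers.

**Step 4**
Reactants: 5 methyl (1R,5R)-5-methyl-2-oxobicyclo[3.1.0]hexane-1-carboxylate
Product: 6 methyl (1R,5R)-5-methyl-2-[(trifluoromethanesulfonyl)oxy]bicyclo[3.1.0]hex-2-ene-1-carboxylate
Conditions: KN(SiMe3)2, THF, −78 °C; PhNTf2, −78 to 0 °C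
Reagents that add atoms: N-phenylbis(trifluoromethanesulfonimide), O=S(=O)(N(c1ccccc1)S(=O)(=O)C(F)(F)F)C(F)(F)F
Why: Enol triflate formation; the ketone can enolize only toward C3 because C1 is quaternary, and the stereocenters are untouched.

**Step 5**
Reactants: 6 methyl (1R,5R)-5-methyl-2-[(trifluoromethanesulfonyl)oxy]bicyclo[3.1.0]hex-2-ene-1-carboxylate
Product: 7 methyl (1R,5R)-5-methyl-2-(propan-2-yl)bicyclo[3.1.0]hex-2-ene-1-carboxylate
Conditions: i-PrZnBr (1.5 equiv), Pd(OAc)2 (2 mol %), CPhos (4 mol %), THF/toluene, rt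
Reagents that add atoms: isopropylzinc bromide, CC(C)[Zn]Br
Why: Negishi cross-coupling of a vinyl triflate with a secondary alkylzinc halide; the biaryl phosphine favours reductive elimination over β-hydride elimination so the branched isopropyl group should be transferred, and the ester and cyclopropane are inert.

**Step 6**
Reactants: 7 methyl (1R,5R)-5-methyl-2-(propan-2-yl)bicyclo[3.1.0]hex-2-ene-1-carboxylate
Product: 9 1-[(1R,5R)-5-methyl-2-(propan-2-yl)bicyclo[3.1.0]hex-2-en-1-yl]ethan-1-one, via silyl ketone 8 (not isolated)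
Conditions: Me3SiCH2Li (2.5 equiv), pentane/THF, 0 °C to rt; then MeOH, rt
Reagents that add atoms: (trimethylsilyl)methyllithium, [Li]C[Si](C)(C)C
Why: Ester-to-methyl-ketone conversion with a Peterson-type reagent: the α-silyl ketone formed by acyl substitution is deprotonated at once by the second equivalent and so protected from over-addition, and methanolysis then cleaves the C–Si bond.

**Step 7**
Reactants: 9 1-[(1R,5R)-5-methyl-2-(propan-2-yl)bicyclo[3.1.0]hex-2-en-1-yl]ethan-1-one
Product: 10 1-[(1R,2R,4S,6S)-6-methyl-2-(propan-2-yl)-3-oxatricyclo[4.1.0.0(2,4)]heptan-1-yl]ethan-1-one (epoxide oxygen trans to the cyclopropane CH2)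
Conditions: mCPBA (1.2 equiv), NaHCO3, CH2Cl2, 0 °C
Reagents that add atoms: 3-chloroperoxybenzoic acid, OOC(=O)c1cccc(Cl)c1
Why: Prilezhaev epoxidation of the only alkene; the peracid should approach anti to the cyclopropane methylene that covers the other face, which places the future C3 oxygen trans to that CH2, and Baeyer–Villiger oxidation of the hindered cyclopropyl ketone is slower.

**Step 8**
Reactants: 10 epoxy ketone
Product: 11 (1R,2R,4S,6S)-1-{1-[(tert-butyldimethylsilyl)oxy]ethenyl}-6-methyl-2-(propan-2-yl)-3-oxatricyclo[4.1.0.0(2,4)]heptane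
Conditions: LiN(i-Pr)2, THF, −78 °C; t-BuMe2SiCl, DMPU, −78 to 0 °C
Reagents that add atoms: tert-butyldimethylsilyl chloride, CC(C)(C)[Si](C)(C)Cl
Why: Kinetic enolate O-silylation; the acetyl CH3 is the only enolizable position, and the epoxide survives at low temperature.

**Step 9**
Reactants: 11 silyl enol ether epoxide
Product: 12 (1R,2R,5R)-1-{1-[(tert-butyldimethylsilyl)oxy]ethenyl}-5-methyl-2-(propan-2-yl)bicyclo[3.1.0]hexan-2-ol (hydroxyl trans to the cyclopropane CH2)
Conditions: LiEt3BH (2 equiv), THF, 0 °C to rt; H2O quench at 0 °C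
Reagents that add atoms: none
Why: SN2 hydride opening of the trisubstituted epoxide at its secondary carbon leaves the C–O bond at the quaternary carbon intact, so the tertiary alcohol keeps the configuration set in step 7; the silyl enol ether is inert to hydride.

**Step 10**
Reactants: 12 vinylcyclopropane; 13 trimethyl(prop-1-yn-1-yl)silane
Product: 14 (3R,8aR)-4-[(tert-butyldimethylsilyl)oxy]-6,8a-dimethyl-3-(propan-2-yl)-7-(trimethylsilyl)-1,2,3,5,8,8a-hexahydroazulen-3-ol
Conditions: [Rh(CO)2Cl]2 (5 mol %), 13 (3 equiv), 1,2-dichloroethane, 80 °C, sealed tube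
Reagents that add atoms: none
Why: Monovalent rhodium coordinates the silyloxyvinyl group and inserts into the adjacent exocyclic cyclopropane bond C1–C6 (strain release) to give a σ-alkyl/π-allyl rhodacyclohexene; the alkyne inserts at the allyl terminus (forming C5–C6 of the azulene) and C(sp2)–C(sp3) reductive elimination then forms C7–C8. The closest known reaction type is the rhodium-catalysed intermolecular [5+2] cycloaddition of oxygen- or alkyl-substituted vinylcyclopropanes with alkynes. Ring B is closed as a two-bond [5+2] annulation onto the intact ring A, the last bond being made by reductive elimination from an eight-membered rhodacycle. No new stereocenter is created: C3 and C8a are carried through and the former bridgehead becomes the sp2 carbon C3a, which is set in step 11. Two selectivities are needed: opening of the CH2 bond and not the ring-fusion bond of the cyclopropane, secured because the fusion bond would give a tertiary alkyl–rhodium at the quaternary carbon (the neopentyl CH2–Rh also has no β-hydrogen); and the orientation of the alkyne, secured by the bulky Me3Si group, which should take the position remote from the first-formed C–C bond and so end on C7 while the methyl-bearing carbon becomes C6. The silyl enol ether keeps the C4 oxygen masked under these neutral conditions.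

**Step 11**
Reactants: 14 cycloadduct
Product: 15 (3R,3aR,8aR)-3-hydroxy-6,8a-dimethyl-3-(propan-2-yl)-7-(trimethylsilyl)-2,3,3a,5,8,8a-hexahydroazulen-4(1H)-one (trans-fused)
Conditions: Bu4NF, AcOH (1.5 equiv each), THF, −20 to 0 °C; then DBU (0.2 equiv), CH2Cl2, rt
Reagents that add atoms: none
Why: Fluoride cleavage of the silyl enol ether and C-protonation of the enolate under buffered conditions, chosen because aqueous acid would ionize the allylic tertiary hydroxyl; C3a is epimerizable and should settle under thermodynamic control in the trans-fused ketone, where the C4 carbonyl is anti to the isopropyl group and hydrogen-bonded to the cis C3 hydroxyl.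

**Step 12**
Reactants: 15 hydroxy ketone
Product: 16 (3R,3aS,4S,8aR)-6,8a-dimethyl-3-(propan-2-yl)-7-(trimethylsilyl)-1,2,3,3a,4,5,8,8a-octahydroazulene-3,4-diol
Conditions: Me4NBH(OAc)3 (5 equiv), MeCN/AcOH (1:1), −30 to 0 °C
Reagents that add atoms: none
Why: Evans–Saksena hydroxyl-directed reduction: the C3 hydroxyl exchanges onto boron and should deliver hydride intramolecularly to the carbonyl face on its own side (the side of the angular methyl, which external hydrides avoid), giving the C4 alcohol cis to H3a.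

**Step 13**
Reactants: 16 vinylsilane diol
Product: 18 (3R,3aS,4S,6R,8aS)-6,8a-dimethyl-3-(propan-2-yl)-7-(trimethylsilyl)-1,2,3,3a,4,5,6,8a-octahydroazulene-3,4,6-triol, via allylic hydroperoxide 17 (not isolated)
Conditions: O2, visible light, tetraphenylporphyrin (1 mol %), CH2Cl2, −20 °C; then PPh3, rt
Reagents that add atoms: dioxygen, O=O
Why: Schenck ene reaction of a vinylsilane: silicon directs hydrogen abstraction to the allylic CH2 geminal to it (C8) and oxygen to the remote alkene carbon C6, so the tertiary hydroperoxide with the C7=C8 alkene should form; oxygen should enter anti to the angular methyl and on the side of the C4 hydroxyl (hydroxyl steering), setting C6, and PPh3 reduces the hydroperoxide.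

**Step 14**
Reactants: 18 silyl triol
Product: 19 (3R,3aS,4S,6R,8aR)-6,8a-dimethyl-3-(propan-2-yl)-1,2,3,3a,4,5,6,8a-octahydroazulene-3,4,6-triol
Conditions: Bu4NF (3 equiv), DMSO, 80 °C
Reagents that add atoms: none
Why: Fluoride-induced protodesilylation of a 2-silyl allylic alcohol (the adjacent alkoxide assists a Brook-type C-to-O silyl transfer), which replaces silicon by hydrogen without moving the alkene; Peterson elimination is blocked because it would give a cyclic allene.

**Step 15**
Reactants: 19 triol; 20 4-(prop-2-en-1-yloxy)benzoic acid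
Product: 21 (3R,3aS,4S,6R,8aR)-3,6-dihydroxy-6,8a-dimethyl-3-(propan-2-yl)-1,2,3,3a,4,5,6,8a-octahydroazulen-4-yl 4-(prop-2-en-1-yloxy)benzoate
Conditions: 20 (3 equiv), EDC·HCl (3 equiv), DMAP (3 equiv), CH2Cl2, rt to 40 °C
Reagents that add atoms: none
Why: Steglich esterification; only the secondary C4 hydroxyl should be acylated because the other two are tertiary, and O-acylation retains the C4 configuration.

**Step 16**
Reactants: 21 allyl-protected ester
Product: 22 (3R,3aS,4S,6R,8aR)-3,6-dihydroxy-6,8a-dimethyl-3-(propan-2-yl)-1,2,3,3a,4,5,6,8a-octahydroazulen-4-yl 4-hydroxybenzoate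
Conditions: Pd(PPh3)4 (5 mol %), morpholine (5 equiv), THF, rt
Reagents that add atoms: none
Why: Tsuji–Trost deallylation: zerovalent palladium ionizes the aryl allyl ether and morpholine traps the π-allyl fragment, leaving the benzoate, the free tertiary allylic alcohol and the ring alkene untouched.

**Compound list**

1 | methyl acetoacetate | COC(=O)CC(C)=O | starting material
2 | 3-chloro-2-methylprop-1-ene | C=C(C)CCl | starting material
3 | methyl 6-methyl-3-oxohept-6-enoate | COC(=O)CC(=O)CCC(C)=C | intermediate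
4 | methyl 2-diazo-6-methyl-3-oxohept-6-enoate | COC(=O)C(=[N+]=[N-])C(=O)CCC(C)=C | intermediate
5 | methyl (1R,5R)-5-methyl-2-oxobicyclo[3.1.0]hexane-1-carboxylate | O=C1CC[C@]2(C)C[C@]12C(=O)OC | intermediate
6 | methyl (1R,5R)-5-methyl-2-[(trifluoromethanesulfonyl)oxy]bicyclo[3.1.0]hex-2-ene-1-carboxylate | O=S(=O)(OC1=CC[C@]2(C)C[C@]12C(=O)OC)C(F)(F)F | intermediate
7 | methyl (1R,5R)-5-methyl-2-(propan-2-yl)bicyclo[3.1.0]hex-2-ene-1-carboxylate | CC(C)C1=CC[C@]2(C)C[C@]12C(=O)OC | intermediate
8 | 1-[(1R,5R)-5-methyl-2-(propan-2-yl)bicyclo[3.1.0]hex-2-en-1-yl]-2-(trimethylsilyl)ethan-1-one (formed as its lithium enolate) | CC(C)C1=CC[C@]2(C)C[C@]12C(=O)C[Si](C)(C)C | intermediate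
9 | 1-[(1R,5R)-5-methyl-2-(propan-2-yl)bicyclo[3.1.0]hex-2-en-1-yl]ethan-1-one | CC(C)C1=CC[C@]2(C)C[C@]12C(C)=O | intermediate
10 | 1-[(1R,2R,4S,6S)-6-methyl-2-(propan-2-yl)-3-oxatricyclo[4.1.0.0(2,4)]heptan-1-yl]ethan-1-one | CC(C)[C@]12O[C@H]1C[C@]3(C)C[C@]23C(C)=O | intermediate
11 | (1R,2R,4S,6S)-1-{1-[(tert-butyldimethylsilyl)oxy]ethenyl}-6-methyl-2-(propan-2-yl)-3-oxatricyclo[4.1.0.0(2,4)]heptane | CC(C)[C@]12O[C@H]1C[C@]3(C)C[C@]23C(=C)O[Si](C)(C)C(C)(C)C | intermediate
12 | (1R,2R,5R)-1-{1-[(tert-butyldimethylsilyl)oxy]ethenyl}-5-methyl-2-(propan-2-yl)bicyclo[3.1.0]hexan-2-ol | CC(C)[C@]1(O)CC[C@]2(C)C[C@]12C(=C)O[Si](C)(C)C(C)(C)C | intermediate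
13 | trimethyl(prop-1-yn-1-yl)silane | CC#C[Si](C)(C)C | starting material
14 | (3R,8aR)-4-[(tert-butyldimethylsilyl)oxy]-6,8a-dimethyl-3-(propan-2-yl)-7-(trimethylsilyl)-1,2,3,5,8,8a-hexahydroazulen-3-ol | CC(C)[C@]1(O)CC[C@]2(C)CC([Si](C)(C)C)=C(C)CC(O[Si](C)(C)C(C)(C)C)=C12 | intermediate
15 | (3R,3aR,8aR)-3-hydroxy-6,8a-dimethyl-3-(propan-2-yl)-7-(trimethylsilyl)-2,3,3a,5,8,8a-hexahydroazulen-4(1H)-one | CC(C)[C@]1(O)CC[C@]2(C)CC([Si](C)(C)C)=C(C)CC(=O)[C@H]21 | intermediate
16 | (3R,3aS,4S,8aR)-6,8a-dimethyl-3-(propan-2-yl)-7-(trimethylsilyl)-1,2,3,3a,4,5,8,8a-octahydroazulene-3,4-diol | CC(C)[C@]1(O)CC[C@]2(C)CC([Si](C)(C)C)=C(C)C[C@H](O)[C@H]21 | intermediate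
17 | (3R,3aS,4S,6R,8aS)-6-hydroperoxy-6,8a-dimethyl-3-(propan-2-yl)-7-(trimethylsilyl)-1,2,3,3a,4,5,6,8a-octahydroazulene-3,4-diol | CC(C)[C@]1(O)CC[C@]2(C)C=C([Si](C)(C)C)[C@](C)(OO)C[C@H](O)[C@H]21 | intermediate
18 | (3R,3aS,4S,6R,8aS)-6,8a-dimethyl-3-(propan-2-yl)-7-(trimethylsilyl)-1,2,3,3a,4,5,6,8a-octahydroazulene-3,4,6-triol | CC(C)[C@]1(O)CC[C@]2(C)C=C([Si](C)(C)C)[C@](C)(O)C[C@H](O)[C@H]21 | intermediate
19 | (3R,3aS,4S,6R,8aR)-6,8a-dimethyl-3-(propan-2-yl)-1,2,3,3a,4,5,6,8a-octahydroazulene-3,4,6-triol | CC(C)[C@]1(O)CC[C@]2(C)C=C[C@](C)(O)C[C@H](O)[C@H]21 | intermediate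
20 | 4-(prop-2-en-1-yloxy)benzoic acid | OC(=O)c1ccc(OCC=C)cc1 | starting material
21 | (3R,3aS,4S,6R,8aR)-3,6-dihydroxy-6,8a-dimethyl-3-(propan-2-yl)-1,2,3,3a,4,5,6,8a-octahydroazulen-4-yl 4-(prop-2-en-1-yloxy)benzoate | CC(C)[C@]1(O)CC[C@]2(C)C=C[C@](C)(O)C[C@H](OC(=O)c3ccc(OCC=C)cc3)[C@H]21 | intermediate
22 | (3R,3aS,4S,6R,8aR)-3,6-dihydroxy-6,8a-dimethyl-3-(propan-2-yl)-1,2,3,3a,4,5,6,8a-octahydroazulen-4-yl 4-hydroxybenzoate | CC(C)[C@]1(O)CC[C@]2(C)C=C[C@](C)(O)C[C@H](OC(=O)c3ccc(O)cc3)[C@H]21 | target

**Step count and risks**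

Total step count: 16. Longest linear sequence: 16 steps (1 to 22); 2, 13 and 20 are commercial.

Steps most likely to fail:

1. Step 10. What may go wrong: the alkyne may insert in the reverse orientation (silicon delivered next to C5, methyl next to C8), or the hindered internal alkyne may engage so slowly that opening of the ring-fusion cyclopropane bond competes. Fallback, setting out from 12 and returning at 19: a reversed insertion would mean the steric rule is the opposite of the one assumed, and propyne would then place its methyl group on C6. This fallback does not cover the slow-engagement case. Cycloaddition of 12 with propyne ([Rh(CO)2Cl]2, 1,2-dichloroethane, 60 °C, sealed) would give the silicon-free silyl enol ether F1. Bu4NF/AcOH would then give the trans-fused ketone F2, and Me4NBH(OAc)3 the diol jaeschkeanadiol F3. Without silicon the oxygenation changes to a hydroxyl-directed epoxidation (VO(acac)2, t-BuOOH) giving the epoxy diol F4, opening with PhSeNa (PhSeSePh, NaBH4, EtOH) at the secondary carbon to the hydroxy selenide F5, and oxidation with H2O2. The selenoxide can eliminate only toward C8, which gives 19.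

2. Step 12. What may go wrong: the tertiary hydroxyl may exchange onto boron too slowly, so that hydride delivery is not intramolecular and facial selectivity is lost. Fallback, setting out from 15 and returning at 16: reduction with an external hydride (NaBH4, CeCl3, MeOH, −78 °C), which should enter anti to the angular methyl, would give the C4-epimeric diol F6. Mitsunobu inversion (4-nitrobenzoic acid, PPh3, DIAD, toluene) would give the 4-nitrobenzoate F7 with the required C4 configuration, and K2CO3/MeOH would release 16.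

3. Step 13. What may go wrong: singlet oxygen may attack the face syn to the angular methyl, or hydrogen abstraction may lose its regiocontrol. Fallback, setting out from 16 and returning at 19 (17 and 18 are bypassed): hydroxyl-directed epoxidation (VO(acac)2, t-BuOOH, CH2Cl2) would give the epoxysilane F8. Bu4NF would replace silicon by hydrogen with retention to give the epoxy diol F4, PhSeNa would give the hydroxy selenide F5, and H2O2 oxidation with selenoxide syn-elimination would give 19.

**Further compounds**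

F1 | step 10 | (3R,8aR)-4-[(tert-butyldimethylsilyl)oxy]-6,8a-dimethyl-3-(propan-2-yl)-1,2,3,5,8,8a-hexahydroazulen-3-ol | CC(C)[C@]1(O)CC[C@]2(C)CC=C(C)CC(O[Si](C)(C)C(C)(C)C)=C12
F2 | step 10 | (3R,3aR,8aR)-3-hydroxy-6,8a-dimethyl-3-(propan-2-yl)-2,3,3a,5,8,8a-hexahydroazulen-4(1H)-one | CC(C)[C@]1(O)CC[C@]2(C)CC=C(C)CC(=O)[C@H]21
F3 | step 10 | (3R,3aS,4S,8aR)-6,8a-dimethyl-3-(propan-2-yl)-1,2,3,3a,4,5,8,8a-octahydroazulene-3,4-diol (jaeschkeanadiol) | CC(C)[C@]1(O)CC[C@]2(C)CC=C(C)C[C@H](O)[C@H]21
F4 | step 10 | 6,7-epoxy-6,8a-dimethyl-3-(propan-2-yl)decahydroazulene-3,4-diol (epoxide oxygen cis to the C4 hydroxyl, trans to the angular methyl) | CC(C)[C@]1(O)CC[C@]2(C)C[C@@H]3O[C@]3(C)C[C@H](O)[C@H]21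
F5 | step 10 | (3R,3aS,4S,6R,7R,8aR)-6,8a-dimethyl-7-(phenylselanyl)-3-(propan-2-yl)decahydroazulene-3,4,6-triol | CC(C)[C@]1(O)CC[C@]2(C)C[C@@H]([Se]c3ccccc3)[C@](C)(O)C[C@H](O)[C@H]21
F6 | step 12 | (3R,3aS,4R,8aR)-6,8a-dimethyl-3-(propan-2-yl)-7-(trimethylsilyl)-1,2,3,3a,4,5,8,8a-octahydroazulene-3,4-diol | CC(C)[C@]1(O)CC[C@]2(C)CC([Si](C)(C)C)=C(C)C[C@@H](O)[C@H]21
F7 | step 12 | (3R,3aS,4S,8aR)-3-hydroxy-6,8a-dimethyl-3-(propan-2-yl)-7-(trimethylsilyl)-1,2,3,3a,4,5,8,8a-octahydroazulen-4-yl 4-nitrobenzoate | CC(C)[C@]1(O)CC[C@]2(C)CC([Si](C)(C)C)=C(C)C[C@H](OC(=O)c3ccc(cc3)[N+](=O)[O-])[C@H]21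
F8 | step 13 | 6,7-epoxy-6,8a-dimethyl-3-(propan-2-yl)-7-(trimethylsilyl)decahydroazulene-3,4-diol (epoxide oxygen cis to the C4 hydroxyl) | CC(C)[C@]1(O)CC[C@]2(C)C[C@]3([Si](C)(C)C)O[C@]3(C)C[C@H](O)[C@H]21
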